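Rings are lettered A to G from the 2,4,6-trioxygenated end ring (A) to the 3,4,5-trioxygenated end ring (G); in ring A, C1 bears the oxygen to ring B, and in rings B to G, C1 bears the ether oxygen coming from the preceding ring.

**Retrosynthetic overview**
- The route rests on the hydroxyls at C4 of ring C and C4 of ring G, each lying between the oxygen-bearing C3 and C5 of its ring. They are added last, by twofold lithiation, borylation and oxidation of a heptamer that has C–H at both sites and MOM ethers only at C3/C5 of rings C and G (eleven methyl ethers elsewhere).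
- The target then follows by MOM removal and exhaustive demethylation.
- The heptamer has six diaryl ether bonds; each is cut between a phenol oxygen flanked by two ortho oxygens (nucleophile) and an aryl carbon with a free ortho position (electrophile).
- Ring pairs B–C and D–E are made as bromo aldehydes by SNAr of 4-bromo-2,6-dimethoxyphenol on 2-fluoro-4,6-dialkoxybenzaldehydes. The bromide is the handle for copper-catalysed O-arylation; the aldehyde is a masked phenol (Baeyer–Villiger).
- No ring is formed; the seven purchased benzene rings are joined in the order A + BC, then DE, then F, then G.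

Key step: step 14

Assumption: 2-fluoro-4,6-dimethoxybenzaldehyde, 4-bromo-2,6-dimethoxyphenol, 2,4,6-trimethoxyphenol and 5-bromoresorcinol are taken as purchasable; all copper couplings and all steps with free electron-rich phenols are run under argon.

**Route**

Step 1
Reactants: 1 2-fluoro-4,6-dimethoxybenzaldehyde
Product: 2 2-fluoro-4,6-dihydroxybenzaldehyde
Conditions: BBr3 (3.5 equiv), CH2Cl2, −78 °C to rt; then H2O
Reagents that add atoms: none
Why: Lewis-acid ether cleavage (bromide attacks the methyl group of the boron-bound ether); the C–F bond is inert and the formyl group is returned on aqueous work-up.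

Step 2
Reactants: 2 2-fluoro-4,6-dihydroxybenzaldehyde; 3 chloromethyl methyl ether
Product: 4 2-fluoro-4,6-bis(methoxymethoxy)benzaldehyde
Conditions: NaH (2.5 equiv), DMF, 0 °C; then MOMCl (2.6 equiv), 0 °C to rt
Reagents that add atoms: chloromethyl methyl ether, COCCl
Why: Williamson-type O-alkylation of both phenoxides; full deprotonation with NaH also engages the hydroxyl that is hydrogen-bonded to the aldehyde.

Step 3
Reactants: 4 2-fluoro-4,6-bis(methoxymethoxy)benzaldehyde; 5 4-bromo-2,6-dimethoxyphenol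
Product: 6 2-(4-bromo-2,6-dimethoxyphenoxy)-4,6-bis(methoxymethoxy)benzaldehyde (rings B and C)
Conditions: Cs2CO3 (1.5 equiv), DMSO, 100 °C
Reagents that add atoms: none
Why: Nucleophilic aromatic substitution by addition–elimination: the phenoxide displaces fluoride ortho to the formyl group through a Meisenheimer adduct, both MOM-oxy groups being meta to fluorine, and the aryl bromide survives because no transition metal is present.

Step 4
Reactants: 7 2,4,6-trimethoxyphenol; 6 bromo aldehyde of rings B and C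
Product: 8 2-[2,6-dimethoxy-4-(2,4,6-trimethoxyphenoxy)phenoxy]-4,6-bis(methoxymethoxy)benzaldehyde (ABC aldehyde)
Conditions: CuI (10 mol %), picolinic acid (20 mol %), K3PO4 (2 equiv), DMSO, 90 °C
Reagents that add atoms: none
Why: Ullmann-type copper-catalysed O-arylation; the bromide has two free ortho positions, so only the phenol is hindered, a case this ligand system tolerates, and aldehyde and MOM ethers are stable to K3PO4.

Step 5
Reactants: 8 ABC aldehyde
Product: 10 2-[2,6-dimethoxy-4-(2,4,6-trimethoxyphenoxy)phenoxy]-4,6-bis(methoxymethoxy)phenol (ABC phenol), via aryl formate 9 (not isolated)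
Conditions: mCPBA (1.2 equiv), NaHCO3, CH2Cl2, 0 °C to rt; Na2SO3 quench; then K2CO3 (cat.), MeOH, rt
Reagents that add atoms: meta-chloroperbenzoic acid, OOC(=O)c1cccc(Cl)c1
Why: Baeyer–Villiger (Dakin-type) oxidation: the trioxygenated aryl group migrates in the Criegee adduct to give the formate, which methanolysis turns into the phenol; the buffer protects the MOM ethers and the near-stoichiometric peracid spares the electron-rich rings.

Step 6
Reactants: 1 2-fluoro-4,6-dimethoxybenzaldehyde; 5 4-bromo-2,6-dimethoxyphenol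
Product: 11 2-(4-bromo-2,6-dimethoxyphenoxy)-4,6-dimethoxybenzaldehyde (rings D and E)
Conditions: Cs2CO3 (1.5 equiv), DMSO, 110 °C
Reagents that add atoms: none
Why: Nucleophilic aromatic substitution of fluoride ortho to formyl, as in step 3.

Step 7
Reactants: 10 ABC phenol; 11 bromo aldehyde of rings D and E
Product: 12 ABCDE aldehyde (ring C C6–O–C1 ring D; ring E carries CHO at C6)
Conditions: CuI (20 mol %), picolinic acid (40 mol %), K3PO4 (2 equiv), DMSO, 100 °C
Reagents that add atoms: none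
Why: Ullmann-type copper-catalysed O-arylation of a phenol flanked by an aryloxy group and a MOM ether with a bromide that has two free ortho positions.

Step 8
Reactants: 12 ABCDE aldehyde
Product: 14 ABCDE phenol (free OH at C6 of ring E), via aryl formate 13 (not isolated)
Conditions: mCPBA (1.2 equiv), NaHCO3, CH2Cl2, 0 °C to rt; Na2SO3 quench; then K2CO3 (cat.), MeOH, rt
Reagents that add atoms: meta-chloroperbenzoic acid, OOC(=O)c1cccc(Cl)c1
Why: Baeyer–Villiger oxidation with migration of the 2,4,6-trioxygenated aryl group, then formate methanolysis, as in step 5.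

Step 9
Reactants: 5 4-bromo-2,6-dimethoxyphenol; 15 benzyl bromide
Product: 16 2-(benzyloxy)-5-bromo-1,3-dimethoxybenzene
Conditions: K2CO3, DMF, rt to 50 °C
Reagents that add atoms: benzyl bromide, BrCc1ccccc1
Why: Williamson ether synthesis (SN2 at the benzylic carbon) masks the hindered hydroxyl so that the bromide can serve as the ring F electrophile.

Step 10
Reactants: 14 ABCDE phenol; 16 2-(benzyloxy)-5-bromo-1,3-dimethoxybenzene
Product: 17 ABCDEF benzyl ether (ring F carries OBn at C4)
Conditions: CuI (20 mol %), picolinic acid (40 mol %), K3PO4 (2 equiv), DMSO, 100 °C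
Reagents that add atoms: none
Why: Ullmann-type copper-catalysed O-arylation of the ring E phenol with a bromide that has two free ortho positions.

Step 11
Reactants: 17 ABCDEF benzyl ether
Product: 18 ABCDEF phenol (free OH at C4 of ring F)
Conditions: H2 (1 atm), 10% Pd/C, EtOAc–MeOH, rt
Reagents that add atoms: none
Why: Hydrogenolysis of the benzyl ether; MOM, methyl and diaryl ethers are not reduced and no aryl halide is left in the molecule.

Step 12
Reactants: 19 5-bromoresorcinol; 3 chloromethyl methyl ether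
Product: 20 1-bromo-3,5-bis(methoxymethoxy)benzene
Conditions: NaH (2.4 equiv), DMF, 0 °C; then MOMCl (2.5 equiv), 0 °C to rt
Reagents that add atoms: chloromethyl methyl ether, COCCl
Why: Williamson-type O-alkylation of both phenoxides.

Step 13
Reactants: 18 ABCDEF phenol; 20 1-bromo-3,5-bis(methoxymethoxy)benzene
Product: 21 heptamer with C–H at C4 of rings C and G, MOM ethers at C3 and C5 of rings C and G, and eleven methyl ethers
Conditions: CuI (20 mol %), picolinic acid (40 mol %), K3PO4 (2 equiv), DMSO, 100 °C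
Reagents that add atoms: none
Why: Ullmann-type copper-catalysed O-arylation; the phenol is a 2,6-dimethoxyphenol like 7 and the bromide has two free ortho positions and two meta oxygens.

Step 14
Reactants: 21 heptamer
Product: 24 heptamer diol (free OH at C4 of ring C and at C4 of ring G), via dilithio heptamer 22 (not isolated), via bis(dimethyl boronate) 23 (not isolated)
Conditions: n-BuLi (2.4 equiv), TMEDA (2.4 equiv), THF, −78 to −30 °C; B(OMe)3 (6 equiv), −78 °C to rt; 30% aq H2O2, 0 °C to rt; Na2S2O3, NH4Cl work-up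
Reagents that add atoms: hydrogen peroxide, OO (oxygen of both new hydroxyls); n-butyllithium, [Li]CCCC, and trimethyl borate, COB(OC)OC, leave atoms only in intermediates 22 and 23
Why: n-BuLi/TMEDA binds to the acetal oxygens of the MOM groups at C3 and C5 of ring C and of ring G and removes the C4 proton held between them, giving in each ring an aryllithium chelated from both sides; B(OMe)3 turns both into aryl boronates, hydroperoxide adds to boron, the aryl group shifts from boron to oxygen, and hydrolysis of the borate esters frees the two phenols. The closest known reaction type is directed ortho-metalation of 1,3-bis(methoxymethoxy)arenes at the carbon between the two ethers, followed by borylation and peroxide oxidation to 2,6-bis(methoxymethoxy)phenols. No ring is closed and no stereocentre is formed. The step needs site selectivity for C4 of rings C and G over C2 of ring C and C2/C6 of ring G (one MOM ether and one diaryl ether oxygen as neighbours), over the methoxy-flanked C3–H and C5–H of ring A and C4–H of ring E, and over the C–H bonds next to a single methoxy group in rings B, D, E and F. It is secured by the two-point chelation that only the MOM pairs offer, by the weak Lewis basicity of diaryl ether oxygens, by the lower directing power of methoxy, and by keeping the base near two equivalents at low temperature.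

Step 15
Reactants: 24 heptamer diol
Product: 25 heptamer hexaol (OH at C3, C4 and C5 of rings C and G; eleven methyl ethers kept)
Conditions: HCl (from AcCl) in MeOH–THF, 40 °C, argon
Reagents that add atoms: none
Why: Acid-catalysed acetal exchange with methanol removes the four MOM groups as dimethoxymethane; doing this before BBr3 keeps bromomethyl methyl ether, an alkylating agent for the electron-rich rings, out of the last step.

Step 16
Reactants: 25 heptamer hexaol
Product: 26 target CNP0351377.0 (seventeen free hydroxyls)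
Conditions: BBr3 (25 equiv), CH2Cl2, −78 °C to rt, argon; then degassed H2O, 0 °C
Reagents that add atoms: none
Why: Exhaustive Lewis-acid demethylation with BBr3; the diaryl ether bonds stay because neither of their carbons can undergo SN2, and work-up under argon protects the polyphenol.

**Compound list**
1 | 2-fluoro-4,6-dimethoxybenzaldehyde | COc1cc(F)c(C=O)c(OC)c1 | starting material
2 | 2-fluoro-4,6-dihydroxybenzaldehyde | Oc1cc(F)c(C=O)c(O)c1 | intermediate
3 | chloromethyl methyl ether | COCCl | starting material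
4 | 2-fluoro-4,6-bis(methoxymethoxy)benzaldehyde | COCOc1cc(F)c(C=O)c(OCOC)c1 | intermediate
5 | 4-bromo-2,6-dimethoxyphenol | COc1cc(Br)cc(OC)c1O | starting material
6 | 2-(4-bromo-2,6-dimethoxyphenoxy)-4,6-bis(methoxymethoxy)benzaldehyde | COCOc1cc(Oc2c(OC)cc(Br)cc2OC)c(C=O)c(OCOC)c1 | intermediate
7 | 2,4,6-trimethoxyphenol | COc1cc(OC)c(O)c(OC)c1 | starting material
8 | ABC aldehyde, 2-[2,6-dimethoxy-4-(2,4,6-trimethoxyphenoxy)phenoxy]-4,6-bis(methoxymethoxy)benzaldehyde | COc1cc(OC)c(Oc2cc(OC)c(Oc3cc(OCOC)cc(OCOC)c3C=O)c(OC)c2)c(OC)c1 | intermediate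
9 | ABC aryl formate (formate ester of 10) | COc1cc(OC)c(Oc2cc(OC)c(Oc3cc(OCOC)cc(OCOC)c3OC=O)c(OC)c2)c(OC)c1 | intermediate
10 | ABC phenol, 2-[2,6-dimethoxy-4-(2,4,6-trimethoxyphenoxy)phenoxy]-4,6-bis(methoxymethoxy)phenol | COc1cc(OC)c(Oc2cc(OC)c(Oc3cc(OCOC)cc(OCOC)c3O)c(OC)c2)c(OC)c1 | intermediate
11 | 2-(4-bromo-2,6-dimethoxyphenoxy)-4,6-dimethoxybenzaldehyde | COc1cc(Oc2c(OC)cc(Br)cc2OC)c(C=O)c(OC)c1 | intermediate
12 | ABCDE aldehyde (CHO at C6 of ring E) | COc1cc(OC)c(Oc2cc(OC)c(Oc3cc(OCOC)cc(OCOC)c3Oc3cc(OC)c(Oc4cc(OC)cc(OC)c4C=O)c(OC)c3)c(OC)c2)c(OC)c1 | intermediate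
13 | ABCDE aryl formate (formate ester of 14) | COc1cc(OC)c(Oc2cc(OC)c(Oc3cc(OCOC)cc(OCOC)c3Oc3cc(OC)c(Oc4cc(OC)cc(OC)c4OC=O)c(OC)c3)c(OC)c2)c(OC)c1 | intermediate
14 | ABCDE phenol (OH at C6 of ring E) | COc1cc(OC)c(Oc2cc(OC)c(Oc3cc(OCOC)cc(OCOC)c3Oc3cc(OC)c(Oc4cc(OC)cc(OC)c4O)c(OC)c3)c(OC)c2)c(OC)c1 | intermediate
15 | benzyl bromide | BrCc1ccccc1 | starting material
16 | 2-(benzyloxy)-5-bromo-1,3-dimethoxybenzene | COc1cc(Br)cc(OC)c1OCc1ccccc1 | intermediate
17 | ABCDEF benzyl ether (OBn at C4 of ring F) | COc1cc(OC)c(Oc2cc(OC)c(Oc3cc(OCOC)cc(OCOC)c3Oc3cc(OC)c(Oc4cc(OC)cc(OC)c4Oc4cc(OC)c(OCc5ccccc5)c(OC)c4)c(OC)c3)c(OC)c2)c(OC)c1 | intermediate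
18 | ABCDEF phenol (OH at C4 of ring F) | COc1cc(OC)c(Oc2cc(OC)c(Oc3cc(OCOC)cc(OCOC)c3Oc3cc(OC)c(Oc4cc(OC)cc(OC)c4Oc4cc(OC)c(O)c(OC)c4)c(OC)c3)c(OC)c2)c(OC)c1 | intermediate
19 | 5-bromoresorcinol (5-bromobenzene-1,3-diol) | Oc1cc(O)cc(Br)c1 | starting material
20 | 1-bromo-3,5-bis(methoxymethoxy)benzene | COCOc1cc(Br)cc(OCOC)c1 | intermediate
21 | heptamer, C–H at C4 of rings C and G, MOM at C3/C5 of rings C and G, eleven OMe | COc1cc(OC)c(Oc2cc(OC)c(Oc3cc(OCOC)cc(OCOC)c3Oc3cc(OC)c(Oc4cc(OC)cc(OC)c4Oc4cc(OC)c(Oc5cc(OCOC)cc(OCOC)c5)c(OC)c4)c(OC)c3)c(OC)c2)c(OC)c1 | intermediate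
22 | dilithio heptamer (Li at C4 of ring C and C4 of ring G) | COc1cc(OC)c(Oc2cc(OC)c(Oc3cc(OCOC)c([Li])c(OCOC)c3Oc3cc(OC)c(Oc4cc(OC)cc(OC)c4Oc4cc(OC)c(Oc5cc(OCOC)c([Li])c(OCOC)c5)c(OC)c4)c(OC)c3)c(OC)c2)c(OC)c1 | intermediate
23 | bis(dimethyl boronate) of the heptamer (B(OMe)2 at C4 of ring C and C4 of ring G) | COc1cc(OC)c(Oc2cc(OC)c(Oc3cc(OCOC)c(B(OC)OC)c(OCOC)c3Oc3cc(OC)c(Oc4cc(OC)cc(OC)c4Oc4cc(OC)c(Oc5cc(OCOC)c(B(OC)OC)c(OCOC)c5)c(OC)c4)c(OC)c3)c(OC)c2)c(OC)c1 | intermediate
24 | heptamer diol (OH at C4 of ring C and C4 of ring G) | COc1cc(OC)c(Oc2cc(OC)c(Oc3cc(OCOC)c(O)c(OCOC)c3Oc3cc(OC)c(Oc4cc(OC)cc(OC)c4Oc4cc(OC)c(Oc5cc(OCOC)c(O)c(OCOC)c5)c(OC)c4)c(OC)c3)c(OC)c2)c(OC)c1 | intermediate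
25 | heptamer hexaol (OH at C3, C4, C5 of rings C and G; eleven OMe) | COc1cc(OC)c(Oc2cc(OC)c(Oc3cc(O)c(O)c(O)c3Oc3cc(OC)c(Oc4cc(OC)cc(OC)c4Oc4cc(OC)c(Oc5cc(O)c(O)c(O)c5)c(OC)c4)c(OC)c3)c(OC)c2)c(OC)c1 | intermediate
26 | CNP0351377.0 | Oc1cc(O)c(Oc2cc(O)c(Oc3cc(O)c(O)c(O)c3Oc3cc(O)c(Oc4cc(O)cc(O)c4Oc4cc(O)c(Oc5cc(O)c(O)c(O)c5)c(O)c4)c(O)c3)c(O)c2)c(O)c1 | target

**Totals**
Total step count: 16
Longest linear sequence: 13 steps (steps 1, 2, 3, 4, 5, 7, 8, 10, 11, 13, 14, 15, 16)

**Steps most likely to fail**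

Step 14. What may go wrong: deprotonation also next to a single MOM ether (C2 of ring C, C2/C6 of ring G) or between two methoxy groups (rings A and E), or metalation of only one of the two rings, so that the diol forms within an isomer mixture. Fallback: both oxygens are carried in from the start as methyl ethers and no C–H hydroxylation is needed; it sets out from 5 and comes back at 26.
- Formylation of purchased 5-fluoro-1,2,3-trimethoxybenzene (Cl2CHOMe, TiCl4, CH2Cl2, 0 °C) should give 6-fluoro-2,3,4-trimethoxybenzaldehyde F1.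
- SNAr of 5 on F1 (Cs2CO3, DMSO) should give 6-(4-bromo-2,6-dimethoxyphenoxy)-2,3,4-trimethoxybenzaldehyde F2.
- Copper-catalysed O-arylation of 7 with F2 should give the permethyl ABC aldehyde F3.
- mCPBA should give the permethyl ABC aryl formate F4, not isolated, and methanolysis the permethyl ABC phenol F5.
- O-arylation of F5 with 11 should give the permethyl ABCDE aldehyde F6, oxidised through the permethyl ABCDE aryl formate F7 to the permethyl ABCDE phenol F8.
- O-arylation of F8 with 16 should give the permethyl ABCDEF benzyl ether F9, and hydrogenolysis the permethyl ABCDEF phenol F10.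
- O-arylation of F10 with purchased 5-bromo-1,2,3-trimethoxybenzene should give the heptadecamethyl ether F11, which BBr3 converts into 26.

Step 7. What may go wrong: slow C–O bond formation at copper, because the phenoxide of 10 is flanked by an aryloxy group and a MOM ether, so that hydrodebromination of 11 and oxidative loss of the phenoxide take over. Fallback: metal-free chain growth one ring at a time; it sets out from 10 and comes back at 12.
- SNAr of the phenoxide of 10 on purchased 4-fluoro-2,6-dimethoxybenzaldehyde (Cs2CO3, DMSO, 110 °C; fluoride para to formyl) should give the ABCD aldehyde F12.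
- Baeyer–Villiger oxidation through the ABCD aryl formate F13, not isolated, should give the ABCD phenol F14.
- SNAr of F14 on 1 should give 12.

Step 16. What may go wrong: incomplete cleavage of the eleven methyl ethers together with air oxidation of the free polyphenol during work-up and chromatography. Fallback: isolation through a stable derivative; it sets out from 25 and comes back at 26.
- After the BBr3 cleavage the crude product is acetylated without exposure to air (Ac2O, pyridine, DMAP) to the heptadecaacetate F15.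
- F15 can be chromatographed on silica, and under-cleaved acetates are separated and resubmitted.
- Methanolysis with HCl in MeOH under argon then releases 26.

**Further compounds**
F1 | step 14 | 6-fluoro-2,3,4-trimethoxybenzaldehyde | COc1cc(F)c(C=O)c(OC)c1OC
F2 | step 14 | 6-(4-bromo-2,6-dimethoxyphenoxy)-2,3,4-trimethoxybenzaldehyde | COc1cc(Oc2c(OC)cc(Br)cc2OC)c(C=O)c(OC)c1OC
F3 | step 14 | permethyl ABC aldehyde (ring C 3,4,5-trimethoxy, CHO at C6) | COc1cc(OC)c(Oc2cc(OC)c(Oc3cc(OC)c(OC)c(OC)c3C=O)c(OC)c2)c(OC)c1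
F4 | step 14 | permethyl ABC aryl formate | COc1cc(OC)c(Oc2cc(OC)c(Oc3cc(OC)c(OC)c(OC)c3OC=O)c(OC)c2)c(OC)c1
F5 | step 14 | permethyl ABC phenol | COc1cc(OC)c(Oc2cc(OC)c(Oc3cc(OC)c(OC)c(OC)c3O)c(OC)c2)c(OC)c1
F6 | step 14 | permethyl ABCDE aldehyde | COc1cc(OC)c(Oc2cc(OC)c(Oc3cc(OC)c(OC)c(OC)c3Oc3cc(OC)c(Oc4cc(OC)cc(OC)c4C=O)c(OC)c3)c(OC)c2)c(OC)c1
F7 | step 14 | permethyl ABCDE aryl formate | COc1cc(OC)c(Oc2cc(OC)c(Oc3cc(OC)c(OC)c(OC)c3Oc3cc(OC)c(Oc4cc(OC)cc(OC)c4OC=O)c(OC)c3)c(OC)c2)c(OC)c1
F8 | step 14 | permethyl ABCDE phenol | COc1cc(OC)c(Oc2cc(OC)c(Oc3cc(OC)c(OC)c(OC)c3Oc3cc(OC)c(Oc4cc(OC)cc(OC)c4O)c(OC)c3)c(OC)c2)c(OC)c1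
F9 | step 14 | permethyl ABCDEF benzyl ether | COc1cc(OC)c(Oc2cc(OC)c(Oc3cc(OC)c(OC)c(OC)c3Oc3cc(OC)c(Oc4cc(OC)cc(OC)c4Oc4cc(OC)c(OCc5ccccc5)c(OC)c4)c(OC)c3)c(OC)c2)c(OC)c1
F10 | step 14 | permethyl ABCDEF phenol | COc1cc(OC)c(Oc2cc(OC)c(Oc3cc(OC)c(OC)c(OC)c3Oc3cc(OC)c(Oc4cc(OC)cc(OC)c4Oc4cc(OC)c(O)c(OC)c4)c(OC)c3)c(OC)c2)c(OC)c1
F11 | step 14 | heptadecamethyl ether of 26 | COc1cc(OC)c(Oc2cc(OC)c(Oc3cc(OC)c(OC)c(OC)c3Oc3cc(OC)c(Oc4cc(OC)cc(OC)c4Oc4cc(OC)c(Oc5cc(OC)c(OC)c(OC)c5)c(OC)c4)c(OC)c3)c(OC)c2)c(OC)c1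
F12 | step 7 | ABCD aldehyde (CHO at C4 of ring D) | COc1cc(OC)c(Oc2cc(OC)c(Oc3cc(OCOC)cc(OCOC)c3Oc3cc(OC)c(C=O)c(OC)c3)c(OC)c2)c(OC)c1
F13 | step 7 | ABCD aryl formate | COc1cc(OC)c(Oc2cc(OC)c(Oc3cc(OCOC)cc(OCOC)c3Oc3cc(OC)c(OC=O)c(OC)c3)c(OC)c2)c(OC)c1
F14 | step 7 | ABCD phenol (OH at C4 of ring D) | COc1cc(OC)c(Oc2cc(OC)c(Oc3cc(OCOC)cc(OCOC)c3Oc3cc(OC)c(O)c(OC)c3)c(OC)c2)c(OC)c1
F15 | step 16 | heptadecaacetate of 26 | CC(=O)Oc1cc(OC(C)=O)c(Oc2cc(OC(C)=O)c(Oc3cc(OC(C)=O)c(OC(C)=O)c(OC(C)=O)c3Oc3cc(OC(C)=O)c(Oc4cc(OC(C)=O)cc(OC(C)=O)c4Oc4cc(OC(C)=O)c(Oc5cc(OC(C)=O)c(OC(C)=O)c(OC(C)=O)c5)c(OC(C)=O)c4)c(OC(C)=O)c3)c(OC(C)=O)c2)c(OC(C)=O)c1
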